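The amounts charged and read so far are these.

| setting | winter | elm | maple |
|---|---|---|---|
| starting material | 1 M | 2.0 M | 2.0 M |
| temperature | 100 °C | 100 °C | 75 °C |
| remark | run made earlier |  |  |
| time |  | 5.0 min | 5.0 min |

winter run (percent of the starting material charged)

| time / s | target / % | isomer of the product / % |
|---|---|---|
| 10.0 | 14.2 | 0.5 |
| 20.0 | 26.8 | 0.2 |
| 40.0 | 54.4 | 1.8 |
| 60.0 | 81.0 | 1.8 |

(readings scatter by 1 percentage point)

- the numbers in the tables scatter by 1 percentage point (one standard deviation)
- the earlier runs do not show what temperature does; that part of a forecast is a guess
- a reading or a percentage of target counts all its forms, free or not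

- which flask leads in share of target in all that became target or isomer of the product ("all alike" within 1.5 percentage points) (elm / maple / all alike)
- share of target in all that became target or isomer of the product, elm
- share of target in all that became target or isomer of the product, maple

Winter holds 81.0% of its 1 M charge as target at 60.0 s, and its readings lie close to a straight line. Target therefore forms at a steady 0.0135 M s⁻¹, a zero-order rise. At that rate, elm's 2.0 M is used up in 148 s, about half of its 5.0 min.

Now divide the rate of isomer by the rate of target, and time drops out. Along a straight rise, isomer over target comes to half of the leak times the time elapsed. Winter's last pair, 1.8% against 81.0%, gives a reading of 7.41 × 10⁻⁴ s⁻¹ for the leak, the fraction of target passing into isomer each second. That isomer reading carries a scatter of 1 percentage point, so this is the weak link.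

In elm, isomer over target is then 5.49% when the rise ends. Target then sits and leaks for 152 s, which brings the share down to 84.7%. For maple, temperature is a guess: if both steps run 5 times slower, the leak shrinks likewise and the share is 97.8%. This reckoning therefore puts maple ahead of elm.

The forecast named maple, with 92% for elm and 97.5% for maple, the latter “helped by low conversion and lower temperature”. Its elm figure stands above the reckoning here.

The flasks give 86.6% for elm and 98.0% for maple, so maple leads.

    starting material → target, rate k1*[starting material]/(1 + ([starting material]/sat1)) (19.0 mM, k = 0.770 s⁻¹, Ea = 101 kJ mol⁻¹)
    target ⇌ isomer of the product (K = 2.60, k = 0.00150 s⁻¹, Ea = 103 kJ mol⁻¹, ΔH = −78.0 kJ mol⁻¹)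
    crystals ⇌ target, rate k3*(cs3 - [target]) while solid is left; crystals form when [target] > cs3 (solubility = 0.640 M, k = 0.0700 s⁻¹)
    (constants at 100 °C)

The link to reforge is which target leaks: crystals do not pass into isomer, dissolved target does. At 5.00 min, elm holds 55.2% of its charge as crystals. With the low solubility of target, and at this hour of reading, elm stands at 86.6%, against 72.7% for the same flask without that limit. At 5.00 min, the neighbour flask charged with 0.80 M holds 0% crystals. The winter leak gives 81.9%, and that flask stands at 70.1%.

All runs were generated by integration from invented constants; the scatter is artificial.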